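Choosing the bath for this charge is a choice between speed and equilibrium: warming hurries the coupling of intermediate with partner, and it also lowers the share of intermediate that substrate can hold.

| flask | substrate | partner | catalyst | temperature | time |
|---|---|---|---|---|---|
| north-east | 0.0050 M | 5.00 mM | 0.50 mM | 20 °C | 6.0 s |
| north-west | 0.0050 M | 5.00 mM | 0.50 mM | 60 °C | 6.0 s |
| west | 0.0050 M | 5.00 mM | 0.50 mM | 40 °C | 6.0 s |
| south-west | 0.0050 M | 5.00 mM | 0.50 mM | 0 °C | 6.0 s |

* which flask leads in amount of target, in percent of the substrate charged ("all alike" within 1.5 percentage points) (north-east / north-west / west / south-west / all alike)
* how much target is there at the end, in percent of the substrate charged: north-east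
* how much target is there at the end, in percent of the substrate charged: north-west
* how much target is there at the end, in percent of the substrate charged: west
* how much target is there at the end, in percent of the substrate charged: south-west

- constants are those at 40 °C; use the activation energies and enthalpies for any other temperature

    target + catalyst ⇌ isomer of the product + catalyst, rate k1*[catalyst]*[target] forward; the back reaction follows from the equilibrium constant (K1 = 0.36, k1 = 930 L mol⁻¹ s⁻¹, Ea1 = 40.0 kJ mol⁻¹, ΔH1 = −32.0 kJ mol⁻¹)
    partner + catalyst + intermediate → catalyst + target (k2 = 48000 L² mol⁻² s⁻¹, Ea2 = 26.0 kJ mol⁻¹)
    substrate + catalyst ⇌ catalyst + intermediate (K3 = 1.8, k3 = 190 L mol⁻¹ s⁻¹, Ea3 = 47.0 kJ mol⁻¹, ΔH3 = −35.0 kJ mol⁻¹)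
    (constants at 40 °C)

Turn the question round. The cold south-west flask could beat the hot north-west flask on equilibrium grounds if the lost share of intermediate outweighed the gain in coupling speed. Suppose substrate and intermediate stood in equilibrium. Intermediate would then be 92.8% of their pool in south-west and 44.5% in north-west. That is a loss by a factor of 2.09, while coupling speeds up 7.9 times between those flasks. The opposite outcome would need these two factors reversed, and this flask stands 3.79 times from equality. This reckoning therefore puts north-west ahead of south-west.

The target in north-west can be estimated from a rate of leakage out of the pool. With partner held at its charge, each step is pseudo-first-order. In north-west, substrate becomes intermediate at 0.281 s⁻¹, intermediate returns at 0.350 s⁻¹, and it couples at 0.219 s⁻¹. The leak constant is the fraction of the pool that leaves for target each second once intermediate has reached its steady share: the coupling constant times the forming constant, over the sum of the three. Here it is 0.0723 s⁻¹. The pool fills over a lag, the inverse of that sum, of 1.18 s, which is shorter than the time. In this reckoning the leak then runs for the rest of the time. Target and isomer of the product share what has leaked according to an equilibrium constant of 0.172, so this reckoning gives 25.1% target in north-west.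

The forecast also names north-west, with 2%, 24.4%, 9.2% and 0.29% for north-east, north-west, west and south-west, on the ground that “its faster substrate-to-intermediate and coupling steps outweigh the less favourable intermediate equilibrium”.

The simulation puts north-west ahead, with target at 1.96% in north-east, 23.5% in north-west, 9.10% in west and 0.287% in south-west.

In north-west, target and isomer of the product relax towards each other with a half-life of 0.0870 s, far shorter than the time of 6.0 s, and the flask ends with 23.5% target beside 3.95% isomer of the product. The leak constant of 0.0723 s⁻¹ gave 25.1% with partner held at its charge, whereas the flask ends at 23.5% with partner at 72.6% of its charge.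

In a neighbour flask, a repeat of north-west at 45 °C with the same charges and time, the three constants become 0.126 s⁻¹, 0.0866 s⁻¹ and 0.140 s⁻¹, so the leak constant is 0.0502 s⁻¹ and the reckoned target 11.3%. The simulated neighbour holds 12.4%.

The constants used here stand for no real mixture.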